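**Plan**

- Retrosynthesis (labdane locants: decalin C1–C10, C17 on C8, side chain C11–C16): cut the C16–O formate, then C12–C13 (B-alkyl coupling of a C9 vinyl group with a (Z)-β-iodo-enoate), then C9–C11 (vinyl onto a C9 ketone, reductive allylic transposition), and last the two ring A bonds C10–C1 and C5–C4.
- Enabling feature: ring B carries oxygen at C6, the C7=C8 bond with C17 on C8, and the C10 methyl. With C9 written as a carbonyl it is the C2v-symmetric 2,6-dimethyl-1,4-benzoquinone, and ring A (C1–C4 onto C10 and C5) is its [4+2] adduct with 4-methylpenta-1,3-diene. The C2=C3 alkene is the only helper and goes in step 2.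
- Forward: ring B is bought as the quinone and ring A is closed last by the cycloaddition. Ring B is then adjusted (C6 carbinol, C7=C8 re-formed next to the C9 ketone), C9 is vinylated and reduced, the side chain is coupled on, C17 is oxidised and C16 is formylated.
- Stereochemistry: C10 from the chiral Lewis acid (desymmetrisation of the quinone); C5 by equilibration to the trans fusion; C6 by dissolving-metal reduction (equatorial); C9 by hydride delivery anti to the C10 methyl; C13=C14 geometry from anti hydroiodination and a stereoretentive coupling.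

Key step: step 1

Assumption: the (S)-catalyst is taken to give the (4aS,8aR) adduct by the usual model for this catalyst class; if the sense proves opposite, the mirror-image catalyst is used. Compound names use naphthalene locants; the discussion uses labdane locants.

**Step 1**
Reactants: 1 2,6-dimethyl-1,4-benzoquinone; 2 4-methylpenta-1,3-diene
Product: 3 (4aS,8aR)-2,5,5,8a-tetramethyl-4a,5,8,8a-tetrahydronaphthalene-1,4-dione (cis-fused)
Conditions: (S)-oxazaborolidinium triflimide [from (S)-diphenylprolinol B-(o-tolyl)oxazaborolidine + Tf2NH] (20 mol%), 2 (3 equiv), CH2Cl2, −78 → −40 °C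
Reagents that add atoms: none
Why: Proposed new method: the cationic boron Lewis acid binds the more basic, less hindered C6 carbonyl (flanked by two C–H), so C10 becomes the most electrophilic carbon; the CH2 terminus of the diene bonds there first and the developing tertiary allyl cation collapses onto C5, a concerted but strongly asynchronous Diels–Alder [4+2] that closes ring A suprafacially (cis fusion) and leaves the second enedione bond C7=C8 in place. The closest known reactions are oxazaborolidinium-catalysed Diels–Alder additions of 2-substituted dienes to methylated benzoquinones, BF3-catalysed additions of alkyl dienes to this quinone, and AlCl3-catalysed additions of 4-methylpenta-1,3-diene to enones; a 4,4-disubstituted diene, which must reach the s-cis form against its cis methyl, has not been shown with an enantioselective quinone catalyst. C10 and C5 are the only new stereocentres: their cis relation follows from the cycloaddition, and their absolute sense from the catalyst, which tells apart the two enantiotopic faces of each C=C bond of the C2v quinone. Regioselectivity (C1 to C10, C4 to C5) is secured twice, by polarisation through the bound C6 carbonyl and by avoidance of vicinal quaternary carbons; the adduct does not react again because its remaining C7=C8 bond is more hindered.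

**Step 2**
Reactants: 3
Product: 5 (2S,4aR,8aR)-2,5,5,8a-tetramethyloctahydronaphthalene-1,4-dione (trans-fused), via cis-fused saturated diketone 4 (not isolated)
Conditions: H2 (1 atm), Pd/C, MeOH, rt; then N2, NaOMe (0.2 equiv), rt
Reagents that add atoms: none
Why: Heterogeneous hydrogenation removes the helper alkene C2=C3 and saturates the enedione C7=C8 (re-formed in step 5), and methoxide then epimerises C5 and C8 through their enolates to the trans-fused diketone with the C8 methyl equatorial, which should be the thermodynamic isomer.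

**Step 3**
Reactants: 5
Product: 6 (1R,2S,4R,4aR,8aR)-2,5,5,8a-tetramethyldecahydronaphthalene-1,4-diol
Conditions: Li, NH3 (l), THF, t-BuOH, −78 °C; NH4Cl
Reagents that add atoms: none
Why: Dissolving-metal reduction of both ketones gives the more stable equatorial carbinols, so the C6 hydroxyl ends cis to H-5 and trans to the C10 methyl, which hydride reagents attacking anti to the two syn-axial methyls would not give; the C9 carbinol configuration is of no consequence.

**Step 4**
Reactants: 6
Product: 7 (1R,2S,4R,4aR,8aR)-4-[(tert-butyldimethylsilyl)oxy]-2,5,5,8a-tetramethyldecahydronaphthalen-1-ol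
Conditions: TBSCl (1.1 equiv), imidazole, DMF, 0 °C → rt
Reagents that add atoms: tert-butyldimethylsilyl chloride, CC(C)(C)[Si](C)(C)Cl
Why: Site-selective silyl ether formation should pick the C6 hydroxyl, which has an open CH2 flank, over the C9 hydroxyl, which sits between the quaternary C10 and the methyl-bearing C8.

**Step 5**
Reactants: 7
Product: 9 (4R,4aR,8aR)-4-[(tert-butyldimethylsilyl)oxy]-2,5,5,8a-tetramethyl-4a,5,6,7,8,8a-hexahydronaphthalen-1(4H)-one, via C9 ketone 8 (not isolated)
Conditions: IBX (2-iodoxybenzoic acid, 3.5 equiv), DMSO/fluorobenzene, 70 °C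
Reagents that add atoms: none
Why: IBX oxidises the C9 carbinol and then dehydrogenates the ketone through its only enol (C8=C9) to the endocyclic enone (IBX α,β-dehydrogenation), which re-forms the C7=C8 bond of the target and erases the C8 stereocentre.

**Step 6**
Reactants: 9
Product: 11 methyl (1R,4R,4aR,8aR)-4-[(tert-butyldimethylsilyl)oxy]-1-ethenyl-2,5,5,8a-tetramethyl-1,4,4a,5,6,7,8,8a-octahydronaphthalen-1-yl carbonate, via magnesium alkoxide 10 (not isolated)
Conditions: CH2=CHMgBr, THF, −78 → 0 °C; then ClCO2Me, −78 °C → rt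
Reagents that add atoms: vinylmagnesium bromide, C=C[Mg]Br; methyl chloroformate, COC(=O)Cl
Why: Grignard 1,2-addition to the non-enolisable enone carbonyl (attack anti to the axial C10 methyl) and acylation of the tertiary alkoxide in the same flask give the bis-allylic carbonate; its C9 configuration is lost in the next step.

**Step 7**
Reactants: 11
Product: 12 (1R,4R,4aR,8aS)-4-[(tert-butyldimethylsilyl)oxy]-1-ethenyl-2,5,5,8a-tetramethyl-1,4,4a,5,6,7,8,8a-octahydronaphthalene
Conditions: Pd(OAc)2 (5 mol%), PBu3 (20 mol%), HCO2H, Et3N, THF, 40 °C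
Reagents that add atoms: none
Why: Palladium-catalysed formate hydrogenolysis of the allylic carbonate (Tsuji reduction) passes through a π-allylpalladium hydride that delivers hydride to the more substituted terminus C9; because the π-allyl equilibrates through its unsubstituted terminus C12, the complex with palladium opposite the axial C10 methyl should react, putting H-9 trans to that methyl and leaving the vinyl group and C7=C8 in place.

**Step 8**
Reactants: 13 methyl 4-hydroxybut-2-ynoate
Product: 14 methyl (2Z)-4-hydroxy-3-iodobut-2-enoate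
Conditions: LiI, AcOH, MeCN, 70 °C
Reagents that add atoms: lithium iodide, [Li+].[I-]
Why: Conjugate hydroiodination of the ynoate (iodide to C3, anti protonation of the allenolate) gives the (Z)-β-iodo-enoate, in which CH2OH is trans to the ester and cannot lactonise.

**Step 9**
Reactants: 14
Product: 15 methyl (2Z)-4-[(tert-butyldimethylsilyl)oxy]-3-iodobut-2-enoate
Conditions: TBSCl, imidazole, CH2Cl2, 0 °C
Reagents that add atoms: tert-butyldimethylsilyl chloride, CC(C)(C)[Si](C)(C)Cl
Why: Standard silyl ether formation protects the primary allylic alcohol against the later allylic oxidation.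

**Step 10**
Reactants: 12; 15
Product: 17 methyl (2E)-3-{[(tert-butyldimethylsilyl)oxy]methyl}-5-[(1R,4R,4aR,8aS)-4-[(tert-butyldimethylsilyl)oxy]-2,5,5,8a-tetramethyl-1,4,4a,5,6,7,8,8a-octahydronaphthalen-1-yl]pent-2-enoate, via B-alkyl-9-BBN adduct 16 (not isolated)
Conditions: 9-BBN, THF, rt; then 15, PdCl2(dppf) (5 mol%), AsPh3, Cs2CO3, DMF/H2O, rt
Reagents that add atoms: none
Why: Anti-Markovnikov hydroboration of the vinyl group (the trisubstituted C7=C8 bond is inert to 9-BBN) followed by B-alkyl Suzuki–Miyaura coupling with retention at the iodo-alkene places C12 cis to the ester and C16 trans to it.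

**Step 11**
Reactants: 17
Product: 19 methyl (2E)-3-{[(tert-butyldimethylsilyl)oxy]methyl}-5-[(1S,4R,4aR,8aS)-4-[(tert-butyldimethylsilyl)oxy]-2-formyl-5,5,8a-trimethyl-1,4,4a,5,6,7,8,8a-octahydronaphthalen-1-yl]pent-2-enoate, via C17 allylic alcohol 18 (not isolated)
Conditions: SeO2, 1,4-dioxane, 80 °C
Reagents that add atoms: selenium dioxide, O=[Se]=O
Why: Riley allylic oxidation (ene reaction at the more substituted end of C7=C8, then [2,3] shift) should take the C8 methyl in preference to the tertiary C9–H and carry the allylic alcohol on to the enal, while the electron-poor enoate alkene does not react.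

**Step 12**
Reactants: 19
Product: 20 methyl (2E)-5-[(1S,4R,4aR,8aS)-2-formyl-4-hydroxy-5,5,8a-trimethyl-1,4,4a,5,6,7,8,8a-octahydronaphthalen-1-yl]-3-(hydroxymethyl)pent-2-enoate
Conditions: HF·pyridine, pyridine, THF, 0 °C → rt
Reagents that add atoms: none
Why: Buffered fluoride desilylation removes both silyl ethers without touching the enal, the enoate or the C6 configuration.

**Step 13**
Reactants: 20
Product: 21 methyl (2E)-3-[(formyloxy)methyl]-5-[(1S,4R,4aR,8aS)-2-formyl-4-hydroxy-5,5,8a-trimethyl-1,4,4a,5,6,7,8,8a-octahydronaphthalen-1-yl]pent-2-enoate (target)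
Conditions: CF3CH2OCHO (3 equiv), THF, 50 °C
Reagents that add atoms: 2,2,2-trifluoroethyl formate, O=COCC(F)(F)F
Why: Chemoselective O-formylation by acyl transfer should take the unhindered primary C16 hydroxyl and leave the secondary C6 hydroxyl, which is flanked by C5 and the peri methyl.

**Compound list**

1 | 2,6-dimethyl-1,4-benzoquinone | CC1=CC(=O)C=C(C)C1=O | starting material
2 | 4-methylpenta-1,3-diene | C=CC=C(C)C | starting material
3 | (4aS,8aR)-2,5,5,8a-tetramethyl-4a,5,8,8a-tetrahydronaphthalene-1,4-dione (cis-fused) | O=C1C(C)=CC(=O)[C@H]2C(C)(C)C=CC[C@@]12C | intermediate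
4 | (2S,4aS,8aR)-2,5,5,8a-tetramethyloctahydronaphthalene-1,4-dione (cis-fused) | O=C1[C@@H](C)CC(=O)[C@H]2C(C)(C)CCC[C@@]12C | intermediate
5 | (2S,4aR,8aR)-2,5,5,8a-tetramethyloctahydronaphthalene-1,4-dione (trans-fused) | O=C1[C@@H](C)CC(=O)[C@@H]2C(C)(C)CCC[C@@]12C | intermediate
6 | (1R,2S,4R,4aR,8aR)-2,5,5,8a-tetramethyldecahydronaphthalene-1,4-diol | O[C@@H]1[C@@H](C)C[C@@H](O)[C@@H]2C(C)(C)CCC[C@@]12C | intermediate
7 | (1R,2S,4R,4aR,8aR)-4-[(tert-butyldimethylsilyl)oxy]-2,5,5,8a-tetramethyldecahydronaphthalen-1-ol | O[C@@H]1[C@@H](C)C[C@@H](O[Si](C)(C)C(C)(C)C)[C@@H]2C(C)(C)CCC[C@@]12C | intermediate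
8 | (2S,4R,4aR,8aR)-4-[(tert-butyldimethylsilyl)oxy]-2,5,5,8a-tetramethyloctahydronaphthalen-1(2H)-one | O=C1[C@@H](C)C[C@@H](O[Si](C)(C)C(C)(C)C)[C@@H]2C(C)(C)CCC[C@@]12C | intermediate
9 | (4R,4aR,8aR)-4-[(tert-butyldimethylsilyl)oxy]-2,5,5,8a-tetramethyl-4a,5,6,7,8,8a-hexahydronaphthalen-1(4H)-one | O=C1C(C)=C[C@@H](O[Si](C)(C)C(C)(C)C)[C@@H]2C(C)(C)CCC[C@@]12C | intermediate
10 | bromomagnesium (1R,4R,4aR,8aR)-4-[(tert-butyldimethylsilyl)oxy]-1-ethenyl-2,5,5,8a-tetramethyl-1,4,4a,5,6,7,8,8a-octahydronaphthalen-1-olate | C=C[C@@]1(O[Mg]Br)C(C)=C[C@@H](O[Si](C)(C)C(C)(C)C)[C@@H]2C(C)(C)CCC[C@@]12C | intermediate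
11 | methyl (1R,4R,4aR,8aR)-4-[(tert-butyldimethylsilyl)oxy]-1-ethenyl-2,5,5,8a-tetramethyl-1,4,4a,5,6,7,8,8a-octahydronaphthalen-1-yl carbonate | C=C[C@@]1(OC(=O)OC)C(C)=C[C@@H](O[Si](C)(C)C(C)(C)C)[C@@H]2C(C)(C)CCC[C@@]12C | intermediate
12 | (1R,4R,4aR,8aS)-4-[(tert-butyldimethylsilyl)oxy]-1-ethenyl-2,5,5,8a-tetramethyl-1,4,4a,5,6,7,8,8a-octahydronaphthalene | C=C[C@@H]1C(C)=C[C@@H](O[Si](C)(C)C(C)(C)C)[C@@H]2C(C)(C)CCC[C@@]12C | intermediate
13 | methyl 4-hydroxybut-2-ynoate | COC(=O)C#CCO | starting material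
14 | methyl (2Z)-4-hydroxy-3-iodobut-2-enoate | COC(=O)/C=C(\I)CO | intermediate
15 | methyl (2Z)-4-[(tert-butyldimethylsilyl)oxy]-3-iodobut-2-enoate | COC(=O)/C=C(\I)CO[Si](C)(C)C(C)(C)C | intermediate
16 | 9-{2-[(1R,4R,4aR,8aS)-4-[(tert-butyldimethylsilyl)oxy]-2,5,5,8a-tetramethyl-1,4,4a,5,6,7,8,8a-octahydronaphthalen-1-yl]ethyl}-9-borabicyclo[3.3.1]nonane | C(C[C@@H]1C(C)=C[C@@H](O[Si](C)(C)C(C)(C)C)[C@@H]2C(C)(C)CCC[C@@]12C)B1C2CCCC1CCC2 | intermediate
17 | methyl (2E)-3-{[(tert-butyldimethylsilyl)oxy]methyl}-5-[(1R,4R,4aR,8aS)-4-[(tert-butyldimethylsilyl)oxy]-2,5,5,8a-tetramethyl-1,4,4a,5,6,7,8,8a-octahydronaphthalen-1-yl]pent-2-enoate | COC(=O)/C=C(\CC[C@@H]1C(C)=C[C@@H](O[Si](C)(C)C(C)(C)C)[C@@H]2C(C)(C)CCC[C@@]12C)CO[Si](C)(C)C(C)(C)C | intermediate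
18 | methyl (2E)-3-{[(tert-butyldimethylsilyl)oxy]methyl}-5-[(1S,4R,4aR,8aS)-4-[(tert-butyldimethylsilyl)oxy]-2-(hydroxymethyl)-5,5,8a-trimethyl-1,4,4a,5,6,7,8,8a-octahydronaphthalen-1-yl]pent-2-enoate | COC(=O)/C=C(\CC[C@@H]1C(CO)=C[C@@H](O[Si](C)(C)C(C)(C)C)[C@@H]2C(C)(C)CCC[C@@]12C)CO[Si](C)(C)C(C)(C)C | intermediate
19 | methyl (2E)-3-{[(tert-butyldimethylsilyl)oxy]methyl}-5-[(1S,4R,4aR,8aS)-4-[(tert-butyldimethylsilyl)oxy]-2-formyl-5,5,8a-trimethyl-1,4,4a,5,6,7,8,8a-octahydronaphthalen-1-yl]pent-2-enoate | COC(=O)/C=C(\CC[C@@H]1C(C=O)=C[C@@H](O[Si](C)(C)C(C)(C)C)[C@@H]2C(C)(C)CCC[C@@]12C)CO[Si](C)(C)C(C)(C)C | intermediate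
20 | methyl (2E)-5-[(1S,4R,4aR,8aS)-2-formyl-4-hydroxy-5,5,8a-trimethyl-1,4,4a,5,6,7,8,8a-octahydronaphthalen-1-yl]-3-(hydroxymethyl)pent-2-enoate | COC(=O)/C=C(\CC[C@@H]1C(C=O)=C[C@@H](O)[C@@H]2C(C)(C)CCC[C@@]12C)CO | intermediate
21 | methyl (2E)-3-[(formyloxy)methyl]-5-[(1S,4R,4aR,8aS)-2-formyl-4-hydroxy-5,5,8a-trimethyl-1,4,4a,5,6,7,8,8a-octahydronaphthalen-1-yl]pent-2-enoate | COC(=O)/C=C(\CC[C@@H]1C(C=O)=C[C@@H](O)[C@@H]2C(C)(C)CCC[C@@]12C)COC=O | target

**Totals**

Total steps: 13. Longest linear sequence: 11 (steps 1–7 and 10–13).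

**Steps most likely to fail**

Step 1. The bound quinone may not tell the two enantiotopic faces of each C=C bond apart well with this hindered diene, or the strong Lewis acid may oligomerise the diene faster than it cycloadds. The fallback replaces asymmetric catalysis by a racemic cycloaddition of known type followed by resolution. It sets out from 1 and 2: BF3·OEt2 in CH2Cl2 at low temperature (or neat diene in a sealed tube without acid) should give the racemic cis-fused adduct F1. Steps 2 and 3 as written then give the racemic trans-fused diketone F2 and the racemic diol F3. F3 is resolved by preparative chromatography on a chiral stationary phase; the (1R,2S,4R,4aR,8aR) enantiomer is compound 6, where the route is rejoined.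

Step 7. Hydride may be delivered to C7 or C12 instead of C9 (conjugated dienes), the skipped diene may isomerise under the palladium hydride, or facial selectivity at C9 may be low. The fallback sets out from 9 and builds the vinyl group by hydroboration logic instead. Wittig methylenation (Ph3P=CH2, toluene, 90 °C) should give the exocyclic diene F4. 9-BBN then NaOH/H2O2 hydroborates the terminal C9=C11 bond from the face opposite the C10 methyl and gives the C11 alcohol F5. Dess–Martin periodinane with NaHCO3 gives the C11 aldehyde F6, which is methylenated at −78 °C (Ph3P=CH2) to give 12, where the route is rejoined.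

Step 4. The two hindered secondary hydroxyls may not be told apart, giving the wrong or a double silyl ether. The fallback sets out from 5 and bypasses steps 3 to 5 by delivering the C6 oxygen as an epoxide from the open face. KN(SiMe3)2 and PhNTf2 at −78 °C (kinetic C7 enolate of the C6 ketone) should give the enol triflate F7. Pd(OAc)2/PPh3, Bu3N and HCO2H reduce it to the C6=C7 alkene F8. mCPBA epoxidises the face opposite the C10 methyl to give the epoxide F9. DBU opens it by β-elimination from the C9 enolate to the hydroxy-enone F10, with the C6–O bond untouched and equatorial. TBSCl/imidazole then gives 9, where the route is rejoined.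

**Further compounds**

F1 | step 1 | racemic cis-fused 2,5,5,8a-tetramethyl-4a,5,8,8a-tetrahydronaphthalene-1,4-dione | O=C1C(C)=CC(=O)[C@H]2C(C)(C)C=CC[C@@]12C.O=C1C(C)=CC(=O)[C@@H]2C(C)(C)C=CC[C@]12C
F2 | step 1 | racemic trans-fused 2,5,5,8a-tetramethyloctahydronaphthalene-1,4-dione (C2 methyl equatorial) | O=C1[C@@H](C)CC(=O)[C@@H]2C(C)(C)CCC[C@@]12C.O=C1[C@H](C)CC(=O)[C@H]2C(C)(C)CCC[C@]12C
F3 | step 1 | racemic 2,5,5,8a-tetramethyldecahydronaphthalene-1,4-diol (relative configuration of 6) | O[C@@H]1[C@@H](C)C[C@@H](O)[C@@H]2C(C)(C)CCC[C@@]12C.O[C@H]1[C@H](C)C[C@H](O)[C@H]2C(C)(C)CCC[C@]12C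
F4 | step 7 | (4R,4aR,8aR)-4-[(tert-butyldimethylsilyl)oxy]-2,5,5,8a-tetramethyl-1-methylidene-1,4,4a,5,6,7,8,8a-octahydronaphthalene | C=C1C(C)=C[C@@H](O[Si](C)(C)C(C)(C)C)[C@@H]2C(C)(C)CCC[C@@]12C
F5 | step 7 | [(1R,4R,4aR,8aS)-4-[(tert-butyldimethylsilyl)oxy]-2,5,5,8a-tetramethyl-1,4,4a,5,6,7,8,8a-octahydronaphthalen-1-yl]methanol | OC[C@@H]1C(C)=C[C@@H](O[Si](C)(C)C(C)(C)C)[C@@H]2C(C)(C)CCC[C@@]12C
F6 | step 7 | (1R,4R,4aR,8aR)-4-[(tert-butyldimethylsilyl)oxy]-2,5,5,8a-tetramethyl-1,4,4a,5,6,7,8,8a-octahydronaphthalene-1-carbaldehyde | O=C[C@@H]1C(C)=C[C@@H](O[Si](C)(C)C(C)(C)C)[C@@H]2C(C)(C)CCC[C@@]12C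
F7 | step 4 | C6 enol triflate of diketone 5 (C6=C7, trans-fused, C9 ketone kept) | O=C1[C@@H](C)C=C(OS(=O)(=O)C(F)(F)F)[C@@H]2C(C)(C)CCC[C@@]12C
F8 | step 4 | trans-fused C6=C7 alkene with C9 ketone (reduced enol triflate) | O=C1[C@@H](C)C=C[C@@H]2C(C)(C)CCC[C@@]12C
F9 | step 4 | C6–C7 epoxide of F8, oxygen on the face opposite the C10 methyl | O=C1[C@@H](C)[C@H]3O[C@H]3[C@@H]2C(C)(C)CCC[C@@]12C
F10 | step 4 | (4R,4aR,8aR)-4-hydroxy-2,5,5,8a-tetramethyl-4a,5,6,7,8,8a-hexahydronaphthalen-1(4H)-one | O=C1C(C)=C[C@@H](O)[C@@H]2C(C)(C)CCC[C@@]12C
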